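I am to read the dusk flask at 5.5 min, so I count how many doublings fit into that time.

| flask | Sub | Cat | time |
|---|---|---|---|
| spring | 0.300 M | 0.0300 M |  |
| autumn | 0.600 M | 0.0300 M |  |
| dusk | 0.0990 M | 0.0300 M | 5.5 min |

| run | time / min | [Prd] / M |
|---|---|---|
| spring run | 0.69 | 0.0057 |
| spring run | 1.4 | 0.0127 |
| spring run | 2.1 | 0.0245 |
| spring run | 2.8 | 0.0409 |
| spring run | 3.4 | 0.0659 |
| spring run | 4.1 | 0.1000 |
| spring run | 4.8 | 0.1426 |
| spring run | 5.5 | 0.1839 |
| autumn run | 0.69 | 0.0050 |
| autumn run | 1.4 | 0.0230 |
| autumn run | 2.1 | 0.0633 |
| autumn run | 2.8 | 0.1675 |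
| autumn run | 3.4 | 0.3067 |
| autumn run | 4.1 | 0.4595 |
| autumn run | 4.8 | 0.5498 |
| autumn run | 5.5 | 0.5826 |

(readings scatter by 9 × 10⁻⁴ M)

- Overall: Sub -> Prd, with Cat as catalyst.
- Constant volume, constant temperature.
- Readings of a species count what is bound in complexes too.
- An order is taken over about fifteen percent of the charge, up and down.

- the exponent of [Sub] in the starting rate at the charge of the spring run (at the point where two percent of the Sub have become Prd) (one fixed amount of Prd, the same in the runs compared)
- Prd in the dusk run at 5.5 min, as a share of the Sub charged

The curves of the spring and autumn runs bend upward at first, so I read them as autocatalysis: Prd makes further Prd from Sub. Between 4.1 min and 4.8 min of the spring run, the rate divided by mean [Prd] and mean [Sub] reads k = 2.81 /M/min.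

My quantity is the doubling time τ = ln(2)/(k·S), with S the Sub charged: the time in which the odds, Prd over Sub left, double. For the dusk flask τ is 2.49 min, so 2.21 doublings fit.

What they multiply is a seed s, the Prd a run behaves as if it began with. Counting the odds back to the start gives 0.00475 M in the spring run and 0.00208 M in the autumn run. The seed of the autumn run is smaller than that of the spring run, so for the dusk flask I guess that s·S stays at the mean of the two runs. That gives the dusk flask a seed of 0.0135 M, and its odds at 5.5 min give a Prd share of 38.6% of the Sub charged.

The forecast says 0.4 for the order and, higher than my figure, 43% for dusk, opening with “The curves are sigmoidal, so Prd is autocatalytic.”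

The flask gives an order of 0.39 and 35.4% in dusk, 3.2 percentage points below my figure.

    Cat + Sub ⇌ Cat.Sub, settled at all times (4.940 /M)
    Cat.Sub + Cat → Prd + 2 Cat (30.96 /M/min)
    Sub + Prd → 2 Prd (2.796 /M/min)
    Cat + Sub → X + Sub (2.166 /M/min)

Counted back at 2.49 min per doubling, the dusk value means a seed of 0.0118 M, less than my 0.0135 M. The dusk flask loses Cat to X: without the path Cat + Sub → X + Sub, the same run reaches 50.0% and not 35.4%. In the autumn run τ is 0.411 min. From Prd at a quarter of the charge to half, the odds grow by a factor 3, which τ puts at 0.652 min, and the autumn run took 0.665 min.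

(The runs were generated by integration on assumed constants; scatter was added.)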